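## The problem

The target (21) is a trans‑fused bicyclo[5.3.0]decene. Ring A is the cyclopentane C1–C5 and ring B the cycloheptene C1, C5–C10 (daucane numbering: C1 quaternary ring‑fusion carbon with a methyl group, C2 carbinol, C3 methylene, C4 tertiary carbinol with the isopropyl group, C5 ring‑fusion CH, C6 acyloxy carbon, C7 methylene, C8=C9 with the methyl on C8, C10 methylene; β is the face of the C1 methyl, α the face of H‑5). There are five stereocentres (C1, C2, C4, C5, C6): the C1 methyl and the C4 hydroxyl are β, whereas H‑5, the isopropyl group, the C2 hydroxyl, the C6 oxygen and C10 are α. The ring fusion is trans (C10 on C1 and C6 on C5 on opposite faces of ring A), so cycloadditions across a C1=C5 bond, or ring closures at C1 or C5 from a tether on the neighbouring carbon, would give the wrong (cis) fusion. C10 is cis to both the isopropyl group and the C2 hydroxyl, so a preformed C4 or C2 carbinol would steer C10 to the wrong face; these two centres should be made after C1 and C5. C4 is flanked 1,3 by the oxygens on C2 and C6, so any two of the three as carbonyls form a β‑diketone and the oxygens must pass through the ketone state one after the other; once C4 is the tertiary β‑alcohol it can deliver hydride to C2 and to C6 from the β face, which is what both α‑carbinols need. The feature the plan uses is the array C2(O)–C1–C5–C4(O) of ring A: it is the carbonyl, α‑carbon, β‑carbon and γ‑oxygen of a 4‑oxygenated cyclopent‑2‑enone, on which a nucleophile (C6) adds to C5 anti to the C4 oxygen and an electrophile (C10) adds to C1 anti to C6, giving two trans relationships. Sensitive points: the C8=C9 bond is β,γ to C6 and can move into conjugation when C6 is a ketone; the tertiary C4 hydroxyl is β to C2 and C6 and can be lost from the ketols by dehydration or retro‑aldol cleavage; the aryl ester does not survive organometallic reagents and must come late.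

## Retrosynthesis

**21 ⇒ 20 ⇒ 19.** The phenol O–Si bond is cut first, then the C2–H bond. The 2α‑hydroxyl sits on the face that an external hydride cannot give (external attack comes anti to the C1 methyl and gives 2β). Making C2 last from ketone 19 by hydride delivery from the 4β‑hydroxyl is preferred to carrying a C2 carbinol through the synthesis. The forward step must reduce a neopentyl ketone in the presence of the aryl ester.

**19 ⇒ 18 ⇒ 16 + 17.** The C2 ketone is masked as a dioxolane (18) and the ester C–O bond is cut to alcohol 16 and the protected acid 17. Acylating while C2 is still a ketal means only one secondary hydroxyl (C6) is present, so no selectivity between C2‑OH and C6‑OH is needed. The acylation must leave the tertiary C4‑OH alone.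

**16 ⇒ 15 ⇒ 14.** The C6–H bond is cut (ketone 15), then the C6 carbonyl is traced to the dithiane 14. Reducing the ketone under direction of the 4β‑hydroxyl is preferred to building the carbinol by addition to an aldehyde, because it needs no extra control element. The dithiane keeps C6 masked while C4 is a ketone, and its hydrolysis must be neutral because 15 is both a β‑ketol and a β,γ‑enone.

**14 ⇒ 13 ⇒ 12 ⇒ 11.** The C4–isopropyl bond is cut (ketone 13), and the ketone is traced through alcohol 12 to silyl ether 11. Adding the isopropyl group at this stage, when C5 is already sp3 and carries the bulky C6 on the β face, gives reliable 1,2‑induction (isopropyl α, hydroxyl β). An earlier installation would put the isopropyl group in the way of C10. The C4 oxygen therefore serves three times: stereocontrol element (11), electrophile (13) and hydride director (14).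

**11 ⇒ 10 ⇒ 9.** The ketal is removed (10) and the C8=C9 bond is cut (9). This bond is remote from C1 and C5, so closing ring B here does not touch the trans fusion. Metathesis of a methallyl arm and an allyl arm fixes the alkene position and the C8 methyl without regiochemical ambiguity. The precursor 9 is a monocyclic cyclopentanone.

**9 ⇒ 3 + 6 (+ allyl iodide), the key disconnection.** The C5–C6 and C1–C10 bonds are cut together. What remains is the enone 3, which has one stereocentre and 12 of its atoms in the target skeleton, and the dithiane 6, which carries C6, C7, C8 and the C8 methyl. The forward reaction must create C5 and the quaternary C1 with the two trans relationships and without loss of the β‑silyloxy group.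

**3 ⇒ 2 ⇒ 1 and 6 ⇒ 5 ⇒ 4.** The C1 methyl is traced to the commercial (R)‑4‑silyloxycyclopentenone 1 through its α‑iodide 2. The methallyl group of 6 is traced to 1,3‑dithiane 4 through its anion 5.

## Roads not taken

**Alternative 1:** (most obvious) Chiral‑pool entry: ozonolysis and aldol ring contraction of (S)‑terpinen‑4‑ol A1 to the cyclopentene carbaldehyde A2, which already holds the C4 carbinol with its isopropyl group, the C1 methyl and C6. The forward key steps would be conjugate addition of a C10 unit to C1, methallylation of the aldehyde and ring‑closing metathesis. It was rejected for two structural reasons. A2 has no oxygen at C2, an unactivated methylene next to the future quaternary carbon. A nucleophile adds to C1 anti to the isopropyl group, whereas the target has C10 and the isopropyl group on the same face.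

**Alternative 2:** Strain‑release (4+3) annulation: cyclopropanation of the vinyl group of dienone A3 with the rhodium carbenoid from methyl 2‑diazobut‑3‑enoate A4 (chiral catalyst such as Rh2(S‑DOSP)4), then Cope rearrangement of the cis‑divinylcyclopropane to A5. One operation would make the C1–C10 bond, the quaternary centre, ring B and the C8=C9 bond. It was rejected because C5 is left sp2 in A5. The only stereocentre (C1, whose methyl and C10 lie almost symmetrically above and below ring A) cannot be trusted to control C4, C5 and C6. In addition there is no oxygen at C2 and the ester on C8 must be degraded to a methyl group, so the steps after the key step give back what it gains.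

**Alternative 3:** (5+2) Cycloaddition of the siloxy‑vinylcyclopropane A6 (C1–C5–C10 cyclopropane on ring A, from an intramolecular cyclopropanation) with propyne A7 under [Rh(CO)2Cl]2 to give A8. This would deliver C7–C10, the C8 methyl, the C8=C9 bond and the C6 oxygen at once, with C1 preset. It was rejected because A8 is again sp2 at C5 (a vinylogous ester). The isopropyl group would then add to C4 anti to the C2 silyloxy group (1,3), but the target needs them cis. The site of cyclopropane cleavage and the orientation of the alkyne are also unproven for this substitution pattern.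

Key step: step 4

Remark: ring carbons are numbered as in daucanes (see "The problem"); compounds 1, 4 and 17 are assumed to be commercially available.

## Steps

Step 1
Reactants: 1 (R)-4-[(tert-butyldimethylsilyl)oxy]cyclopent-2-en-1-one
Product: 2 (R)-4-[(tert-butyldimethylsilyl)oxy]-2-iodocyclopent-2-en-1-one
Conditions: I2, pyridine, CH2Cl2, 0 °C to rt
Reagents that add atoms: iodine, II
Why: α‑Iodination of the enone by conjugate addition of pyridine, iodination of the enolate and elimination; the silyl ether and the C4 stereocentre are not involved.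

Step 2
Reactants: 2 (R)-4-[(tert-butyldimethylsilyl)oxy]-2-iodocyclopent-2-en-1-one
Product: 3 (R)-4-[(tert-butyldimethylsilyl)oxy]-2-methylcyclopent-2-en-1-one
Conditions: MeZnCl, Pd(PPh3)4 (5 mol %), THF, rt
Reagents that add atoms: methylzinc chloride, C[Zn]Cl
Why: Negishi coupling of the α‑iodoenone (oxidative addition of zerovalent palladium into the vinylic C–I bond, transmetalation from zinc); the neutral conditions should spare the base‑sensitive β‑silyloxy enone.

Step 3
Reactants: 4 1,3-dithiane
Product: 6 2-(2-methylprop-2-en-1-yl)-1,3-dithiane, via 2-lithio-1,3-dithiane 5 (not isolated)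
Conditions: n-BuLi, THF, −30 °C; then 3-chloro-2-methylprop-1-ene, −78 °C to rt
Reagents that add atoms: 3-chloro-2-methylprop-1-ene, CC(=C)CCl
Why: Corey–Seebach alkylation: lithiation of the dithiane and SN2 reaction with the allylic chloride.

Step 4
Reactants: 6 2-(2-methylprop-2-en-1-yl)-1,3-dithiane; 3 (R)-4-[(tert-butyldimethylsilyl)oxy]-2-methylcyclopent-2-en-1-one
Product: 9 (2R,3R,4R)-4-[(tert-butyldimethylsilyl)oxy]-2-methyl-3-[2-(2-methylprop-2-en-1-yl)-1,3-dithian-2-yl]-2-(prop-2-en-1-yl)cyclopentan-1-one, via 2-lithio-2-(2-methylprop-2-en-1-yl)-1,3-dithiane 7 (not isolated), via lithium enolate 8 (not isolated)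
Conditions: n-BuLi, THF, −25 °C; HMPA, −78 °C; add 3; then allyl iodide, −78 to −30 °C
Reagents that add atoms: allyl iodide, C=CCI
Why: Three components are joined around ring A in one flask: the lithiated dithiane 7 (an acyl‑anion equivalent for C6 that already carries C7, C8 and the C8 methyl) adds 1,4 to enone 3, and the resulting lithium enolate 8 is C‑allylated at C1. The closest known reaction types are the conjugate addition–enolate alkylation of 4‑silyloxycyclopent‑2‑enones used for prostaglandins and the tandem addition of lithiated dithianes and allylic halides to 2‑methylcyclopent‑2‑enone. No ring is closed; the step forms the C5–C6 and C1–C10 bonds. C5 is set by the C4 silyloxy group: the bulky nucleophile attacks the enone face anti to it, so C6 becomes β and H‑5 α. C1 is set by the new C5 substituent: allyl iodide approaches the planar enolate anti to the dithianyl group, so C10 becomes α and the methyl β, which is the trans relationship of the future ring fusion. The step needs 1,4‑ over 1,2‑addition, which HMPA secures by giving a solvent‑separated ion pair of the sulfur‑stabilized anion. It needs C‑ over O‑alkylation, for which the lithium enolate and the soft, reactive allylic iodide are chosen. It also needs the silyloxy group to stay, which holds because the enolate is formed regiospecifically toward C1 and is trapped at low temperature before it can equilibrate toward C3.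

Step 5
Reactants: 9 (2R,3R,4R)-4-[(tert-butyldimethylsilyl)oxy]-2-methyl-3-[2-(2-methylprop-2-en-1-yl)-1,3-dithian-2-yl]-2-(prop-2-en-1-yl)cyclopentan-1-one
Product: 10 (3R,3aR,8aR)-3-[(tert-butyldimethylsilyl)oxy]-6,8a-dimethyl-2,3,3a,5,8,8a-hexahydro-1H-spiro[azulene-4,2'-[1,3]dithian]-1-one
Conditions: second-generation Grubbs catalyst (5 mol %), CH2Cl2 (5 mM), 40 °C
Reagents that add atoms: none
Why: Ring‑closing metathesis closes ring B at C8=C9; the allyl group initiates and the methallyl alkene closes, so the trisubstituted alkene and its methyl can only end up at C8. The trans‑1,2 arms on ring A and the gem‑disubstituted C6 favour the seven‑membered ring, and no stereocentre is touched.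

Step 6
Reactants: 10 (3R,3aR,8aR)-3-[(tert-butyldimethylsilyl)oxy]-6,8a-dimethyl-2,3,3a,5,8,8a-hexahydro-1H-spiro[azulene-4,2'-[1,3]dithian]-1-one
Product: 11 (3'R,3a'R,8a'R)-3'-[(tert-butyldimethylsilyl)oxy]-6',8a'-dimethyl-2',3',3a',5',8',8a'-hexahydrodispiro[[1,3]dioxolane-2,1'-azulene-4',2''-[1,3]dithiane]
Conditions: 1,2-bis(trimethylsilyloxy)ethane, TMSOTf (10 mol %), CH2Cl2, −78 to −20 °C
Reagents that add atoms: 1,2-bis(trimethylsilyloxy)ethane, C[Si](C)(C)OCCO[Si](C)(C)C
Why: Silyl‑triflate‑catalysed ketalization masks the C2 carbonyl so that C2 and C4 are never ketones at the same time; the aprotic, low‑temperature conditions should avoid β‑elimination of the C4 silyloxy group and leave the dithiane alone.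

Step 7
Reactants: 11 (3'R,3a'R,8a'R)-3'-[(tert-butyldimethylsilyl)oxy]-6',8a'-dimethyl-2',3',3a',5',8',8a'-hexahydrodispiro[[1,3]dioxolane-2,1'-azulene-4',2''-[1,3]dithiane]
Product: 12 (3'R,3a'R,8a'R)-6',8a'-dimethyl-2',3',3a',5',8',8a'-hexahydrodispiro[[1,3]dioxolane-2,1'-azulene-4',2''-[1,3]dithian]-3'-ol
Conditions: TBAF, THF, rt to 40 °C
Reagents that add atoms: none
Why: Fluoride cleavage of the silyl ether; with C2 as a ketal there is no carbonyl β to the liberated hydroxyl, so no elimination pathway exists.

Step 8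
Reactants: 12 (3'R,3a'R,8a'R)-6',8a'-dimethyl-2',3',3a',5',8',8a'-hexahydrodispiro[[1,3]dioxolane-2,1'-azulene-4',2''-[1,3]dithian]-3'-ol
Product: 13 (3a'R,8a'R)-6',8a'-dimethyl-3a',5',8',8a'-tetrahydrodispiro[[1,3]dioxolane-2,1'-azulene-4',2''-[1,3]dithian]-3'(2'H)-one
Conditions: (COCl)2, DMSO, CH2Cl2, −78 °C; Et3N, −78 to 0 °C
Reagents that add atoms: none
Why: Swern oxidation converts the C4 carbinol, having done its work as control element, into the ketone; activated DMSO tolerates the dithiane and the alkene, and the low temperature should keep C5 (now α to the ketone) from epimerizing.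

Step 9
Reactants: 13 (3a'R,8a'R)-6',8a'-dimethyl-3a',5',8',8a'-tetrahydrodispiro[[1,3]dioxolane-2,1'-azulene-4',2''-[1,3]dithian]-3'(2'H)-one
Product: 14 (3'R,3a'R,8a'R)-6',8a'-dimethyl-3'-(propan-2-yl)-2',3',3a',5',8',8a'-hexahydrodispiro[[1,3]dioxolane-2,1'-azulene-4',2''-[1,3]dithian]-3'-ol
Conditions: i-PrMgCl, LaCl3·2LiCl (30 mol %), THF, −20 to 0 °C; aqueous work-up
Reagents that add atoms: isopropylmagnesium chloride, CC(C)[Mg]Cl
Why: Lanthanum‑promoted 1,2‑addition of the Grignard reagent, which suppresses enolization and β‑hydride reduction of hindered ketones. The nucleophile should approach C4 from the α face, anti to the dithiane‑bearing C6 on the neighbouring C5 and anti to the axial C1 methyl, so the isopropyl group ends α and the hydroxyl β.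

Step 10
Reactants: 14 (3'R,3a'R,8a'R)-6',8a'-dimethyl-3'-(propan-2-yl)-2',3',3a',5',8',8a'-hexahydrodispiro[[1,3]dioxolane-2,1'-azulene-4',2''-[1,3]dithian]-3'-ol
Product: 15 (3'R,3a'R,8a'R)-3'-hydroxy-6',8a'-dimethyl-3'-(propan-2-yl)-2',3',3a',8a'-tetrahydro-5'H-spiro[[1,3]dioxolane-2,1'-azulen]-4'(8'H)-one
Conditions: MeI, CaCO3, MeCN–H2O (9:1), 45 °C
Reagents that add atoms: water, O
Why: Dithiane hydrolysis by S‑methylation under buffered, near‑neutral conditions unveils the C6 ketone, so the β,γ‑alkene should not move into conjugation and the ketol should not cleave. C5 already has the more stable configuration, with C6 trans to the isopropyl group.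

Step 11
Reactants: 15 (3'R,3a'R,8a'R)-3'-hydroxy-6',8a'-dimethyl-3'-(propan-2-yl)-2',3',3a',8a'-tetrahydro-5'H-spiro[[1,3]dioxolane-2,1'-azulen]-4'(8'H)-one
Product: 16 (3'R,3a'S,4'S,8a'R)-6',8a'-dimethyl-3'-(propan-2-yl)-2',3',3a',4',5',8a'-hexahydro-8'H-spiro[[1,3]dioxolane-2,1'-azulene]-3',4'-diol
Conditions: Me4NBH(OAc)3, MeCN–AcOH (1:1), −30 °C
Reagents that add atoms: none
Why: Evans–Saksena reduction: the tertiary 4β‑hydroxyl exchanges onto boron and delivers hydride through a six‑membered transition state to the β face of the C6 carbonyl, giving the 6α‑alcohol. The reagent does not reduce undirected ketones, the ketal or the alkene.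

Step 12
Reactants: 16 (3'R,3a'S,4'S,8a'R)-6',8a'-dimethyl-3'-(propan-2-yl)-2',3',3a',4',5',8a'-hexahydro-8'H-spiro[[1,3]dioxolane-2,1'-azulene]-3',4'-diol; 17 4-[(tert-butyldimethylsilyl)oxy]benzoic acid
Product: 18 (3'R,3a'S,4'S,8a'R)-3'-hydroxy-6',8a'-dimethyl-3'-(propan-2-yl)-2',3',3a',4',5',8a'-hexahydro-8'H-spiro[[1,3]dioxolane-2,1'-azulen]-4'-yl 4-[(tert-butyldimethylsilyl)oxy]benzoate
Conditions: DCC, DMAP (20 mol %), CH2Cl2, rt
Reagents that add atoms: none
Why: Steglich esterification of the only secondary hydroxyl (C6); the tertiary C4 hydroxyl is not acylated under these conditions, and the phenol is silylated to prevent self‑acylation.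

Step 13
Reactants: 18 (3'R,3a'S,4'S,8a'R)-3'-hydroxy-6',8a'-dimethyl-3'-(propan-2-yl)-2',3',3a',4',5',8a'-hexahydro-8'H-spiro[[1,3]dioxolane-2,1'-azulen]-4'-yl 4-[(tert-butyldimethylsilyl)oxy]benzoate
Product: 19 (3R,3aS,4S,8aR)-3-hydroxy-6,8a-dimethyl-1-oxo-3-(propan-2-yl)-1,2,3,3a,4,5,8,8a-octahydroazulen-4-yl 4-[(tert-butyldimethylsilyl)oxy]benzoate
Conditions: PPTS (0.3 equiv), THF–H2O (3:1), 50 °C
Reagents that add atoms: water, O
Why: Mild acid hydrolysis of the dioxolane frees the C2 ketone; the weakly acidic conditions are of the kind that β‑ketols of the prostaglandin E type tolerate, and the aryl silyl ether and the ester are stable at this pH.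

Step 14
Reactants: 19 (3R,3aS,4S,8aR)-3-hydroxy-6,8a-dimethyl-1-oxo-3-(propan-2-yl)-1,2,3,3a,4,5,8,8a-octahydroazulen-4-yl 4-[(tert-butyldimethylsilyl)oxy]benzoate
Product: 20 (1S,3R,3aS,4S,8aR)-1,3-dihydroxy-6,8a-dimethyl-3-(propan-2-yl)-1,2,3,3a,4,5,8,8a-octahydroazulen-4-yl 4-[(tert-butyldimethylsilyl)oxy]benzoate
Conditions: Me4NBH(OAc)3, MeCN–AcOH (1:1), −30 to 0 °C
Reagents that add atoms: none
Why: Second Evans–Saksena reduction: the same 4β‑hydroxyl delivers hydride across ring A to the β face of C2, the face shielded from external hydride by the C1 methyl, giving the trans‑1,3‑diol with the 2α‑hydroxyl. The ester is inert to the triacetoxyborohydride.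

Step 15
Reactants: 20 (1S,3R,3aS,4S,8aR)-1,3-dihydroxy-6,8a-dimethyl-3-(propan-2-yl)-1,2,3,3a,4,5,8,8a-octahydroazulen-4-yl 4-[(tert-butyldimethylsilyl)oxy]benzoate
Product: 21 (1S,3R,3aS,4S,8aR)-1,3-dihydroxy-6,8a-dimethyl-3-(propan-2-yl)-1,2,3,3a,4,5,8,8a-octahydroazulen-4-yl 4-hydroxybenzoate
Conditions: TBAF, AcOH, THF, 0 °C
Reagents that add atoms: none
Why: Buffered fluoride cleaves the aryl silyl ether selectively; the hindered benzoate and the three hydroxyl groups should be unaffected.

## Compound list

1 | (R)-4-[(tert-butyldimethylsilyl)oxy]cyclopent-2-en-1-one | O=C1C=C[C@H](O[Si](C)(C)C(C)(C)C)C1 | starting material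
2 | (R)-4-[(tert-butyldimethylsilyl)oxy]-2-iodocyclopent-2-en-1-one | O=C1C(I)=C[C@H](O[Si](C)(C)C(C)(C)C)C1 | intermediate
3 | (R)-4-[(tert-butyldimethylsilyl)oxy]-2-methylcyclopent-2-en-1-one | O=C1C(C)=C[C@H](O[Si](C)(C)C(C)(C)C)C1 | intermediate
4 | 1,3-dithiane | C1CSCSC1 | starting material
5 | 2-lithio-1,3-dithiane | [Li]C1SCCCS1 | intermediate
6 | 2-(2-methylprop-2-en-1-yl)-1,3-dithiane | CC(=C)CC1SCCCS1 | intermediate
7 | 2-lithio-2-(2-methylprop-2-en-1-yl)-1,3-dithiane | CC(=C)CC1([Li])SCCCS1 | intermediate
8 | lithium (3R,4R)-4-[(tert-butyldimethylsilyl)oxy]-2-methyl-3-[2-(2-methylprop-2-en-1-yl)-1,3-dithian-2-yl]cyclopent-1-en-1-olate | CC1=C(O[Li])C[C@@H](O[Si](C)(C)C(C)(C)C)[C@@H]1C2(CC(C)=C)SCCCS2 | intermediate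
9 | (2R,3R,4R)-4-[(tert-butyldimethylsilyl)oxy]-2-methyl-3-[2-(2-methylprop-2-en-1-yl)-1,3-dithian-2-yl]-2-(prop-2-en-1-yl)cyclopentan-1-one | C=CC[C@]1(C)[C@@H](C2(CC(C)=C)SCCCS2)[C@H](O[Si](C)(C)C(C)(C)C)CC1=O | intermediate
10 | (3R,3aR,8aR)-3-[(tert-butyldimethylsilyl)oxy]-6,8a-dimethyl-2,3,3a,5,8,8a-hexahydro-1H-spiro[azulene-4,2'-[1,3]dithian]-1-one | CC1=CC[C@]2(C)[C@@H](C3(SCCCS3)C1)[C@H](O[Si](C)(C)C(C)(C)C)CC2=O | intermediate
11 | (3'R,3a'R,8a'R)-3'-[(tert-butyldimethylsilyl)oxy]-6',8a'-dimethyl-2',3',3a',5',8',8a'-hexahydrodispiro[[1,3]dioxolane-2,1'-azulene-4',2''-[1,3]dithiane] | CC1=CC[C@]2(C)[C@@H](C3(SCCCS3)C1)[C@H](O[Si](C)(C)C(C)(C)C)CC24OCCO4 | intermediate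
12 | (3'R,3a'R,8a'R)-6',8a'-dimethyl-2',3',3a',5',8',8a'-hexahydrodispiro[[1,3]dioxolane-2,1'-azulene-4',2''-[1,3]dithian]-3'-ol | CC1=CC[C@]2(C)[C@@H](C3(SCCCS3)C1)[C@H](O)CC24OCCO4 | intermediate
13 | (3a'R,8a'R)-6',8a'-dimethyl-3a',5',8',8a'-tetrahydrodispiro[[1,3]dioxolane-2,1'-azulene-4',2''-[1,3]dithian]-3'(2'H)-one | CC1=CC[C@]2(C)[C@@H](C3(SCCCS3)C1)C(=O)CC24OCCO4 | intermediate
14 | (3'R,3a'R,8a'R)-6',8a'-dimethyl-3'-(propan-2-yl)-2',3',3a',5',8',8a'-hexahydrodispiro[[1,3]dioxolane-2,1'-azulene-4',2''-[1,3]dithian]-3'-ol | CC1=CC[C@]2(C)[C@@H](C3(SCCCS3)C1)[C@](O)(C(C)C)CC24OCCO4 | intermediate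
15 | (3'R,3a'R,8a'R)-3'-hydroxy-6',8a'-dimethyl-3'-(propan-2-yl)-2',3',3a',8a'-tetrahydro-5'H-spiro[[1,3]dioxolane-2,1'-azulen]-4'(8'H)-one | CC1=CC[C@]2(C)[C@@H](C(=O)C1)[C@](O)(C(C)C)CC24OCCO4 | intermediate
16 | (3'R,3a'S,4'S,8a'R)-6',8a'-dimethyl-3'-(propan-2-yl)-2',3',3a',4',5',8a'-hexahydro-8'H-spiro[[1,3]dioxolane-2,1'-azulene]-3',4'-diol | CC1=CC[C@]2(C)[C@@H]([C@@H](O)C1)[C@](O)(C(C)C)CC24OCCO4 | intermediate
17 | 4-[(tert-butyldimethylsilyl)oxy]benzoic acid | CC(C)(C)[Si](C)(C)Oc1ccc(cc1)C(O)=O | starting material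
18 | (3'R,3a'S,4'S,8a'R)-3'-hydroxy-6',8a'-dimethyl-3'-(propan-2-yl)-2',3',3a',4',5',8a'-hexahydro-8'H-spiro[[1,3]dioxolane-2,1'-azulen]-4'-yl 4-[(tert-butyldimethylsilyl)oxy]benzoate | CC1=CC[C@]2(C)[C@@H]([C@@H](OC(=O)c3ccc(O[Si](C)(C)C(C)(C)C)cc3)C1)[C@](O)(C(C)C)CC24OCCO4 | intermediate
19 | (3R,3aS,4S,8aR)-3-hydroxy-6,8a-dimethyl-1-oxo-3-(propan-2-yl)-1,2,3,3a,4,5,8,8a-octahydroazulen-4-yl 4-[(tert-butyldimethylsilyl)oxy]benzoate | CC1=CC[C@]2(C)[C@@H]([C@@H](OC(=O)c3ccc(O[Si](C)(C)C(C)(C)C)cc3)C1)[C@](O)(C(C)C)CC2=O | intermediate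
20 | (1S,3R,3aS,4S,8aR)-1,3-dihydroxy-6,8a-dimethyl-3-(propan-2-yl)-1,2,3,3a,4,5,8,8a-octahydroazulen-4-yl 4-[(tert-butyldimethylsilyl)oxy]benzoate | CC1=CC[C@]2(C)[C@@H]([C@@H](OC(=O)c3ccc(O[Si](C)(C)C(C)(C)C)cc3)C1)[C@](O)(C(C)C)C[C@@H]2O | intermediate
21 | (1S,3R,3aS,4S,8aR)-1,3-dihydroxy-6,8a-dimethyl-3-(propan-2-yl)-1,2,3,3a,4,5,8,8a-octahydroazulen-4-yl 4-hydroxybenzoate | CC1=CC[C@]2(C)[C@@H]([C@@H](OC(=O)c3ccc(O)cc3)C1)[C@](O)(C(C)C)C[C@@H]2O | target

## Step count and least certain steps

Total step count: 15. Longest linear sequence: 14 steps (1 → 2 → 3 → 9 → 10 → … → 21); step 3 is a one‑step side branch.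

**Step 4 (key step).** What may go wrong: 1,2‑addition of the hindered tertiary dithianyl anion to the carbonyl, proton transfer within the enolate followed by loss of silanolate (β‑elimination), or incomplete C‑allylation of the tetrasubstituted enolate. Fallback, which divides the C6–C8 fragment: starting from 3, the unhindered parent anion 5 (from 4) is added in THF/HMPA and the enolate is allylated as before to give the 3-(1,3-dithian-2-yl)cyclopentanone F1. Its C2 carbonyl is ketalized as in step 6 to give the dioxolane F2. The dithiane C–H of F2 is lithiated (t‑BuLi, THF/HMPA) and alkylated with 3‑bromo‑2‑methylprop‑1‑ene to give the diene ketal F3. Ring‑closing metathesis of F3 with the second‑generation Grubbs catalyst returns to the route at 11.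

**Step 5.** What may go wrong: binding of the ruthenium carbene by the dithiane sulfur atoms and slow closure onto the 1,1‑disubstituted alkene, so that oligomerization through the allyl group takes over. Fallback, which removes sulfur before metathesis: starting from 9, hydrolysis of the dithiane (MeI, CaCO3, aqueous MeCN) gives the acyclic‑arm diketone F4, and ring closure of F4 gives the bicyclic diketone F5. The less hindered ring‑B carbonyl (C6) of F5 is converted back into the dithiane (propane‑1,3‑dithiol, BF3·OEt2, −20 °C; the C2 carbonyl next to the quaternary carbon should react more slowly), which returns to the route at 10.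

**Step 9.** What may go wrong: reduction of the hindered ketone by β‑hydride transfer from the secondary Grignard reagent, or enolization toward C3 with opening of the neighbouring dioxolane. Fallback, which adds an sp2 nucleophile and reduces afterwards: starting from 13, addition of isopropenylmagnesium bromide (LaCl3·2LiCl) gives the isopropenyl carbinol F6. Diimide reduction of its 1,1‑disubstituted alkene (2‑nitrobenzenesulfonylhydrazide, Et3N), which should leave the trisubstituted ring alkene, returns to the route at 14.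

**Step 14.** What may go wrong: poor facial selectivity if internal hydride delivery across ring A to the neopentyl carbonyl is slow and external attack from the α face (anti to the C1 methyl) competes. Fallback, which accepts the sterically favoured epimer and inverts it: starting from 19, NaBH4 reduction gives the 2β-alcohol F7. Mitsunobu reaction of F7 with 4‑nitrobenzoic acid (PPh3, DIAD) gives the inverted 2α-(4-nitrobenzoate) F8. K2CO3 in methanol at 0 °C should remove the activated nitrobenzoate and the aryl silyl ether while the hindered C6 benzoate, deactivated as its phenoxide, survives; this returns to the route at 21.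

## Further compounds

F1 | step 4 | (2R,3R,4R)-4-[(tert-butyldimethylsilyl)oxy]-3-(1,3-dithian-2-yl)-2-methyl-2-(prop-2-en-1-yl)cyclopentan-1-one | C=CC[C@]1(C)[C@@H](C2SCCCS2)[C@H](O[Si](C)(C)C(C)(C)C)CC1=O
F2 | step 4 | ethylene ketal (1,3-dioxolane at the ring carbonyl) of F1 | C=CC[C@]1(C)[C@@H](C2SCCCS2)[C@H](O[Si](C)(C)C(C)(C)C)CC13OCCO3
F3 | step 4 | ethylene ketal (1,3-dioxolane at the ring carbonyl) of 9 | C=CC[C@]1(C)[C@@H](C2(CC(C)=C)SCCCS2)[C@H](O[Si](C)(C)C(C)(C)C)CC13OCCO3
F4 | step 5 | (2R,3R,4R)-4-[(tert-butyldimethylsilyl)oxy]-2-methyl-3-(3-methylbut-3-enoyl)-2-(prop-2-en-1-yl)cyclopentan-1-one | C=CC[C@]1(C)[C@@H](C(=O)CC(C)=C)[C@H](O[Si](C)(C)C(C)(C)C)CC1=O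
F5 | step 5 | (3R,3aR,8aR)-3-[(tert-butyldimethylsilyl)oxy]-6,8a-dimethyl-2,3,3a,5,8,8a-hexahydroazulene-1,4-dione | CC1=CC[C@]2(C)[C@@H](C(=O)C1)[C@H](O[Si](C)(C)C(C)(C)C)CC2=O
F6 | step 9 | isopropenyl analogue of 14 (prop-1-en-2-yl in place of propan-2-yl at the tertiary carbinol) | CC1=CC[C@]2(C)[C@@H](C3(SCCCS3)C1)[C@](O)(C(C)=C)CC24OCCO4
F7 | step 14 | 2β-epimer of 20 (1R,3R,3aS,4S,8aR) | CC1=CC[C@]2(C)[C@@H]([C@@H](OC(=O)c3ccc(O[Si](C)(C)C(C)(C)C)cc3)C1)[C@](O)(C(C)C)C[C@H]2O
F8 | step 14 | 2α-(4-nitrobenzoate) of 20 | CC1=CC[C@]2(C)[C@@H]([C@@H](OC(=O)c3ccc(O[Si](C)(C)C(C)(C)C)cc3)C1)[C@](O)(C(C)C)C[C@@H]2OC(=O)c5ccc(cc5)[N+](=O)[O-]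
A1 | alternative 1 | (S)-terpinen-4-ol [(S)-4-methyl-1-(propan-2-yl)cyclohex-3-en-1-ol] | CC1=CC[C@](O)(C(C)C)CC1
A2 | alternative 1 | (R)-5-hydroxy-2-methyl-5-(propan-2-yl)cyclopent-1-ene-1-carbaldehyde | CC1=C(C=O)[C@](O)(C(C)C)CC1
A3 | alternative 2 | 2-ethenyl-3-methylcyclopent-2-en-1-one | CC1=C(C=C)C(=O)CC1
A4 | alternative 2 | methyl 2-diazobut-3-enoate | COC(=O)C(=[N+]=[N-])C=C
A5 | alternative 2 | methyl (8aR)-8a-methyl-3-oxo-1,2,3,5,8,8a-hexahydroazulene-6-carboxylate | COC(=O)C1=CC[C@@]2(C)CCC(=O)C2=CC1
A6 | alternative 3 | 4-[(tert-butyldimethylsilyl)oxy]-1-{1-[(tert-butyldimethylsilyl)oxy]ethenyl}-5-methylbicyclo[3.1.0]hexan-2-one (cyclopropane methylene and ring silyloxy group cis) | O=C1C[C@H](O[Si](C)(C)C(C)(C)C)[C@]2(C)C[C@]12C(=C)O[Si](C)(C)C(C)(C)C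
A7 | alternative 3 | propyne | CC#C
A8 | alternative 3 | (1S,8aR)-1,4-bis[(tert-butyldimethylsilyl)oxy]-6,8a-dimethyl-1,2,8,8a-tetrahydroazulen-3(5H)-one | CC1=CC[C@@]2(C)[C@@H](O[Si](C)(C)C(C)(C)C)CC(=O)C2=C(O[Si](C)(C)C(C)(C)C)C1
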